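**Strategy.** Everything rests on cutting ring C. The pyranone segment O1–C2–C3–C4 bridges C8a and C4a of the fully substituted ring A. It can therefore be assembled from an ortho-iodophenol (C8a–OH, C4a–I), carbon monoxide (C4) and a terminal arylacetylene (C3, C2, ring B). One palladium-catalysed operation makes C4a–C4, C4–C3 and O1–C2 and closes ring C. The precursor is a hexasubstituted iodophenol in which the second oxygen beside iodine, the future O5, carries benzyl rather than methyl. With a dibenzylated alkyne, one final hydrogenolysis then frees all three phenols, and no selective demethylation next to the 3-methoxy group is required.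

Key step: step 8

Remark on the chemistry: the target has no stereocentre, no configurationally stable axis and no configurable double bond. It is achiral, so no enantiomer has to be selected.

Step 1
Reactants: 1 2,3,4-trimethoxybenzaldehyde
Product: 2 5-bromo-2,3,4-trimethoxybenzaldehyde
Conditions: NBS (1.05 equiv), MeCN, rt, dark
Reagents that add atoms: N-bromosuccinimide O=C1CCC(=O)N1Br
Why: Electrophilic aromatic bromination should go to C5, which is ortho to the 4-OMe, para to the 2-OMe and meta to CHO, whereas C6 is ortho to CHO and activated only by the twisted 3-OMe, so the formyl group tells the two ends of the trimethoxy array apart.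

Step 2
Reactants: 2 5-bromo-2,3,4-trimethoxybenzaldehyde
Product: 4 5-bromo-2,3,4-trimethoxyphenol, via 5-bromo-2,3,4-trimethoxyphenyl formate 3 (not isolated)
Conditions: mCPBA, CH2Cl2, 0 °C → rt; then K2CO3 (0.2 equiv), MeOH, rt
Reagents that add atoms: 3-chloroperoxybenzoic acid O=C(OO)c1cccc(Cl)c1
Why: In this Baeyer–Villiger (Dakin-type) oxidation the aryl group with ortho and para methoxy donors migrates in preference to hydride, and methanol then transesterifies the formate.

Step 3
Reactants: 4 5-bromo-2,3,4-trimethoxyphenol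
Product: 5 1-(benzyloxy)-5-bromo-2,3,4-trimethoxybenzene
Conditions: BnBr, K2CO3, DMF, rt
Reagents that add atoms: benzyl bromide BrCc1ccccc1
Why: This is a Williamson ether synthesis on the only acidic OH, and it marks the future O5 with a hydrogenolysable group.

Step 4
Reactants: 5 1-(benzyloxy)-5-bromo-2,3,4-trimethoxybenzene
Product: 8 5-(benzyloxy)-2,3,4-trimethoxyphenol, via [5-(benzyloxy)-2,3,4-trimethoxyphenyl]lithium 6 (not isolated), via lithium [5-(benzyloxy)-2,3,4-trimethoxyphenyl]trimethoxyborate 7 (not isolated)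
Conditions: n-BuLi, THF, −78 °C; B(OMe)3, −78 °C → rt; AcOH, 30% H2O2, 0 °C → rt
Reagents that add atoms: hydrogen peroxide OO; n-butyllithium [Li]CCCC (lithium of 6 and 7 only); trimethyl borate COB(OC)OC (boron unit of 7 only)
Why: Bromine–lithium exchange at −78 °C outruns benzylic deprotonation, and borylation followed by peroxide-induced 1,2-aryl shift (boronate oxidation) places the hydroxyl exactly where bromine stood.

Step 5
Reactants: 8 5-(benzyloxy)-2,3,4-trimethoxyphenol
Product: 9 3-(benzyloxy)-2-iodo-4,5,6-trimethoxyphenol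
Conditions: NIS (1.0 equiv), dry MeCN, −20 → 0 °C, dark
Reagents that add atoms: N-iodosuccinimide O=C1CCC(=O)N1I
Why: In this electrophilic aromatic iodination the oxygenated ring has a single C–H, ortho to OH and OBn and para to OMe, while the benzyl phenyl ring is far less nucleophilic, so only one isomer can form.

Step 6
Reactants: 10 2,4-dihydroxybenzaldehyde
Product: 11 2,4-bis(benzyloxy)benzaldehyde
Conditions: BnBr (2.3 equiv), K2CO3, DMF, 60 °C
Reagents that add atoms: benzyl bromide BrCc1ccccc1
Why: This is a double Williamson etherification, with warming and excess halide to bring the hydrogen-bonded 2-OH to full conversion.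

Step 7
Reactants: 11 2,4-bis(benzyloxy)benzaldehyde
Product: 12 2,4-bis(benzyloxy)-1-ethynylbenzene
Conditions: dimethyl (1-diazo-2-oxopropyl)phosphonate, K2CO3, MeOH–THF, rt
Reagents that add atoms: dimethyl (1-diazo-2-oxopropyl)phosphonate CC(=O)C(=[N+]=[N-])P(=O)(OC)OC
Why: The Ohira–Bestmann variant of the Seyferth–Gilbert homologation turns a non-enolisable aryl aldehyde into the terminal alkyne in one mild basic step that leaves benzyl ethers alone.

Step 8
Reactants: 9 3-(benzyloxy)-2-iodo-4,5,6-trimethoxyphenol; 12 2,4-bis(benzyloxy)-1-ethynylbenzene (1.2 equiv); 13 carbon monoxide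
Product: 16 5-(benzyloxy)-2-[2,4-bis(benzyloxy)phenyl]-6,7,8-trimethoxy-4H-chromen-4-one (5,2',4'-tris(benzyloxy)-6,7,8-trimethoxyflavone), via ortho-hydroxyaryl ynone 14 (not isolated), via diethylamino enaminone 15 (not isolated)
Conditions: PdCl2(dppf) (5 mol %), CO (20 bar), Et2NH, 120 °C, autoclave, no copper salt
Reagents that add atoms: carbon monoxide [C-]#[O+] (compound 13); diethylamine CCNCC (enters intermediate 15 only and leaves again)
Why: Pd(0) adds oxidatively into the C4a–I bond of 9, CO inserts to give the aroyl–palladium species, and alkyne 12, deprotonated by the amine, is transferred and reductively eliminated to ynone 14; this is the carbonylative Sonogashira coupling of 2-iodophenols, the established flavone annulation. Diethylamine then adds conjugatively to 14 and gives the push–pull enaminone 15, whose alkene geometry is irrelevant because the reacting carbon itself enters the ring. Ring C closes when the C8a phenol oxygen attacks that carbon (future C2) in a 6-endo addition and diethylamine is expelled, an addition–elimination that restores the C2=C3 bond. No stereocentre is created. Two selectivities are needed: CO uptake must outrun direct alkynylation and palladium insertion into the neighbouring benzyl ring, which CO pressure, the absence of copper and the absence of a carboxylate or carbonate base should secure, and 6-endo must beat 5-exo closure, which the enaminone relay secures because the carbon next to the carbonyl is no longer electrophilic. Ring-A regiochemistry cannot go astray, since only one of the two oxygens flanking iodine is free.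

Step 9
Reactants: 16 5,2',4'-tris(benzyloxy)-6,7,8-trimethoxyflavone
Product: 18 5-(benzyloxy)-2-[2,4-bis(benzyloxy)phenyl]-3-hydroxy-6,7,8-trimethoxy-4H-chromen-4-one, via flavone 2,3-epoxide 17 (not isolated)
Conditions: DMDO (acetone solution, 3 equiv), CH2Cl2, 0 °C → rt; concentrate; p-TsOH (cat.), CH2Cl2, rt
Reagents that add atoms: dimethyldioxirane CC1(C)OO1
Why: The dioxirane epoxidises the enol-ether-like C2=C3 bond, and acid then opens the oxirane at C2 (cation stabilised by O1 and the aryl group) with loss of H3, which should give the flavonol and erase both stereocentres of racemic 17.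

Step 10
Reactants: 18 5,2',4'-tris(benzyloxy)-3-hydroxy-6,7,8-trimethoxyflavone
Product: 19 5-(benzyloxy)-2-[2,4-bis(benzyloxy)phenyl]-3,6,7,8-tetramethoxy-4H-chromen-4-one
Conditions: MeI, K2CO3, acetone, reflux
Reagents that add atoms: iodomethane CI
Why: This is a Williamson O-methylation of the only free hydroxyl in the molecule, so no selectivity question arises.

Step 11
Reactants: 19 5,2',4'-tris(benzyloxy)-3,6,7,8-tetramethoxyflavone
Product: 20 5,2',4'-trihydroxy-3,6,7,8-tetramethoxyflavone (target)
Conditions: H2 (1 atm), 10% Pd/C, EtOAc–MeOH, rt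
Reagents that add atoms: none
Why: Catalytic hydrogenolysis cleaves the three aryl benzyl ethers under neutral conditions that touch neither the methyl ethers nor the tetrasubstituted C2=C3 bond of the 3-methoxyflavone.

**Compound list**

1 | 2,3,4-trimethoxybenzaldehyde | COc1ccc(C=O)c(OC)c1OC | starting material
2 | 5-bromo-2,3,4-trimethoxybenzaldehyde | COc1c(Br)cc(C=O)c(OC)c1OC | intermediate
3 | 5-bromo-2,3,4-trimethoxyphenyl formate | COc1c(Br)cc(OC=O)c(OC)c1OC | intermediate (not isolated)
4 | 5-bromo-2,3,4-trimethoxyphenol | COc1c(Br)cc(O)c(OC)c1OC | intermediate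
5 | 1-(benzyloxy)-5-bromo-2,3,4-trimethoxybenzene | COc1c(Br)cc(OCc2ccccc2)c(OC)c1OC | intermediate
6 | [5-(benzyloxy)-2,3,4-trimethoxyphenyl]lithium | [Li]c1cc(OCc2ccccc2)c(OC)c(OC)c1OC | intermediate (not isolated)
7 | lithium [5-(benzyloxy)-2,3,4-trimethoxyphenyl]trimethoxyborate | [Li+].CO[B-](OC)(OC)c1cc(OCc2ccccc2)c(OC)c(OC)c1OC | intermediate (not isolated)
8 | 5-(benzyloxy)-2,3,4-trimethoxyphenol | COc1c(O)cc(OCc2ccccc2)c(OC)c1OC | intermediate
9 | 3-(benzyloxy)-2-iodo-4,5,6-trimethoxyphenol | COc1c(O)c(I)c(OCc2ccccc2)c(OC)c1OC | intermediate (key-step precursor)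
10 | 2,4-dihydroxybenzaldehyde | O=Cc1ccc(O)cc1O | starting material
11 | 2,4-bis(benzyloxy)benzaldehyde | O=Cc1ccc(OCc2ccccc2)cc1OCc1ccccc1 | intermediate
12 | 2,4-bis(benzyloxy)-1-ethynylbenzene | C#Cc1ccc(OCc2ccccc2)cc1OCc1ccccc1 | intermediate (key-step precursor)
13 | carbon monoxide | [C-]#[O+] | starting material
14 | 1-[2-(benzyloxy)-6-hydroxy-3,4,5-trimethoxyphenyl]-3-[2,4-bis(benzyloxy)phenyl]prop-2-yn-1-one | COc1c(O)c(C(=O)C#Cc2ccc(OCc3ccccc3)cc2OCc2ccccc2)c(OCc2ccccc2)c(OC)c1OC | intermediate (not isolated)
15 | (E)-1-[2-(benzyloxy)-6-hydroxy-3,4,5-trimethoxyphenyl]-3-[2,4-bis(benzyloxy)phenyl]-3-(diethylamino)prop-2-en-1-one (drawn E; geometry without consequence) | CCN(CC)/C(=C/C(=O)c1c(O)c(OC)c(OC)c(OC)c1OCc1ccccc1)c1ccc(OCc2ccccc2)cc1OCc1ccccc1 | intermediate (not isolated)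
16 | 5-(benzyloxy)-2-[2,4-bis(benzyloxy)phenyl]-6,7,8-trimethoxy-4H-chromen-4-one | COc1c(OC)c(OCc2ccccc2)c2c(=O)cc(-c3ccc(OCc4ccccc4)cc3OCc3ccccc3)oc2c1OC | intermediate (key-step product)
17 | 2,3-epoxide of 16 (oxirane cis-fused to ring C; racemic, one enantiomer drawn) | O=C1[C@@H]2O[C@]2(c2ccc(OCc3ccccc3)cc2OCc2ccccc2)Oc2c(OC)c(OC)c(OC)c(OCc3ccccc3)c21 | intermediate (not isolated)
18 | 5-(benzyloxy)-2-[2,4-bis(benzyloxy)phenyl]-3-hydroxy-6,7,8-trimethoxy-4H-chromen-4-one | COc1c(OC)c(OCc2ccccc2)c2c(=O)c(O)c(-c3ccc(OCc4ccccc4)cc3OCc3ccccc3)oc2c1OC | intermediate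
19 | 5-(benzyloxy)-2-[2,4-bis(benzyloxy)phenyl]-3,6,7,8-tetramethoxy-4H-chromen-4-one | COc1c(OC)c(OCc2ccccc2)c2c(=O)c(OC)c(-c3ccc(OCc4ccccc4)cc3OCc3ccccc3)oc2c1OC | intermediate
20 | 5,2',4'-trihydroxy-3,6,7,8-tetramethoxyflavone (achiral) | COc1c(OC)c(O)c2c(=O)c(OC)c(-c3ccc(O)cc3O)oc2c1OC | target

**Step count.** Total steps: 11. Longest linear sequence: 9 (steps 1–5 and 8–11). Steps 6–7 form the convergent branch.

**Steps most likely to fail**

**Step 8.**
- Risk: oxidative addition into an electron-rich C–I bond flanked on both sides may be slow. That would leave room for loss of iodine by reduction, capture of the acyl–palladium by the amine, coupling without CO uptake, or palladium insertion into the adjacent benzyl ring.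
- Fallback: it sets out from 8 and 12 and rejoins at 14, hence 16. C4 is brought in as a formyl carbon, without iodide, palladium or CO.
- Magnesium-mediated ortho-formylation of phenol 8 (MgCl2, Et3N, paraformaldehyde, MeCN, reflux) should hit the only free ring carbon. It should give 2-(benzyloxy)-6-hydroxy-3,4,5-trimethoxybenzaldehyde F1.
- Alkyne 12 is deprotonated (n-BuLi, THF, −78 °C) to lithium [2,4-bis(benzyloxy)phenyl]acetylide F2.
- Two equivalents of F2 add to F1 to give racemic 3-(benzyloxy)-2-{3-[2,4-bis(benzyloxy)phenyl]-1-hydroxyprop-2-yn-1-yl}-4,5,6-trimethoxyphenol F3.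
- MnO2 (CH2Cl2, rt) oxidises the benzylic–propargylic carbinol to ynone 14.
- Warm Et2NH in EtOH then closes 14 through 15 to 16.

**Step 9.**
- Risk: epoxidation of a C2=C3 bond shielded by the twisted ortho-substituted B ring may be slow. Oxidation of the electron-rich rings or of benzylic C–H bonds by excess dioxirane could then compete.
- Fallback: it sets out from 16 and rejoins at 18. Deprotonation replaces alkene oxidation.
- LDA (THF, −78 °C) removes H3 to give the 3-lithio derivative of 16 F4.
- B(OMe)3 traps F4 as the lithium (flavon-3-yl)trimethoxyborate F5.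
- AcOH/H2O2 converts the C–B bond into the C3–OH of 18.

**Step 5.**
- Risk: the iodonium source may oxidatively dearomatise the para-alkoxyphenol instead of substituting its C–H bond.
- Fallback: it sets out from 8 and rejoins at 9. The iodine is delivered to a carbanion rather than to the free phenol.
- MOMCl/iPr2NEt (CH2Cl2) gives 1-(benzyloxy)-2,3,4-trimethoxy-5-(methoxymethoxy)benzene F6.
- n-BuLi (THF, −78 → −20 °C) metalates the carbon between OMOM and OBn (cooperative directed ortho-metalation). This gives [2-(benzyloxy)-3,4,5-trimethoxy-6-(methoxymethoxy)phenyl]lithium F7.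
- I2 gives 1-(benzyloxy)-2-iodo-4,5,6-trimethoxy-3-(methoxymethoxy)benzene F8.
- HCl in MeOH removes the acetal to give 9.

**Further compounds**

F1 | step 8 | 2-(benzyloxy)-6-hydroxy-3,4,5-trimethoxybenzaldehyde | COc1c(O)c(C=O)c(OCc2ccccc2)c(OC)c1OC
F2 | step 8 | lithium [2,4-bis(benzyloxy)phenyl]acetylide | [Li]C#Cc1ccc(OCc2ccccc2)cc1OCc1ccccc1
F3 | step 8 | 3-(benzyloxy)-2-{3-[2,4-bis(benzyloxy)phenyl]-1-hydroxyprop-2-yn-1-yl}-4,5,6-trimethoxyphenol (racemic) | COc1c(O)c(C(O)C#Cc2ccc(OCc3ccccc3)cc2OCc2ccccc2)c(OCc2ccccc2)c(OC)c1OC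
F4 | step 9 | 3-lithio derivative of 16 | COc1c(OC)c(OCc2ccccc2)c2c(=O)c([Li])c(-c3ccc(OCc4ccccc4)cc3OCc3ccccc3)oc2c1OC
F5 | step 9 | lithium (flavon-3-yl)trimethoxyborate derived from 16 | [Li+].COc1c(OC)c(OCc2ccccc2)c2c(=O)c([B-](OC)(OC)OC)c(-c3ccc(OCc4ccccc4)cc3OCc3ccccc3)oc2c1OC
F6 | step 5 | 1-(benzyloxy)-2,3,4-trimethoxy-5-(methoxymethoxy)benzene | COCOc1cc(OCc2ccccc2)c(OC)c(OC)c1OC
F7 | step 5 | [2-(benzyloxy)-3,4,5-trimethoxy-6-(methoxymethoxy)phenyl]lithium | COCOc1c([Li])c(OCc2ccccc2)c(OC)c(OC)c1OC
F8 | step 5 | 1-(benzyloxy)-2-iodo-4,5,6-trimethoxy-3-(methoxymethoxy)benzene | COCOc1c(I)c(OCc2ccccc2)c(OC)c(OC)c1OC
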